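Ring B is disconnected by a retro-Cope/retro-cyclopropanation: sp3 C1 sits between C5 and C10 in ring B while C4 and C9 carry oxygen, the cyclohepta-1,4-diene pattern (C5=C6, C9=C10) that a C5–C1–C10 cyclopropane with vinyl groups on C5 and C10 leaves behind. One rhodium-carbenoid step on an acyclic (E)-vinyl diazoketone carrying a 2-silyloxydiene closes ring A by cyclopropanation, closes ring B by [3,3] shift and sets quaternary C1. The dienone then receives the C5 hydrogen and C6 oxygen by syn hydroboration, the C4 isopropyl carbinol, the C8 methylene, the C9 alcohol and the ester. Numbering: ring A C1–C5, ring B C1, C5–C10; C14 on C8, C15 on C1.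

Key step: step 8

Assumption: the antipode of the dirhodium catalyst that gives (1R)-15 is fixed by experiment; bicyclic compounds are named with the atom numbers above (bicyclo[5.3.0]decane core C1–C10), not with von Baeyer locants.

Step 1
Reactants: 1 2-methyl-1,3-dithiane; 2 methacrolein
Product: 4 2-methyl-1-(2-methyl-1,3-dithian-2-yl)prop-2-en-1-ol, via 2-lithio-2-methyl-1,3-dithiane 3 (not isolated)
Conditions: n-BuLi, THF, −30 °C; then 2, −78 °C; then H2O
Reagents that add atoms: none
Why: Corey–Seebach umpolung, in which the lithiated dithiane adds 1,2 to the enal in THF and delivers a masked acetyl group next to a methallyl carbinol; the carbinol centre is racemic and is erased in step 2.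

Step 2
Reactants: 4 2-methyl-1-(2-methyl-1,3-dithian-2-yl)prop-2-en-1-ol; 5 triethyl orthoacetate
Product: 7 ethyl (4E)-4-methyl-5-(2-methyl-1,3-dithian-2-yl)pent-4-enoate, via ketene acetal 6 (not isolated)
Conditions: 5 (excess), EtCO2H (cat.), 140 °C, EtOH distilled off
Reagents that add atoms: none
Why: Johnson–Claisen rearrangement through a chair transition state with the bulky dithianyl group equatorial, which puts it trans to the new CH2CH2CO2Et chain and so fixes the (E)-trisubstituted alkene that becomes C1=C10.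

Step 3
Reactants: 7 ethyl (4E)-4-methyl-5-(2-methyl-1,3-dithian-2-yl)pent-4-enoate
Product: 8 (4E)-N-methoxy-N,4-dimethyl-5-(2-methyl-1,3-dithian-2-yl)pent-4-enamide
Conditions: MeNH(OMe)·HCl, LiN(SiMe3)2, THF, −20 → 0 °C
Reagents that add atoms: N,O-dimethylhydroxylamine hydrochloride, CNOC.Cl
Why: Weinreb amide formation by aminolysis of the ester with the lithium amide made in the flask, carried out while the ketone is still masked as the dithiane so that no second electrophile competes.

Step 4
Reactants: 8 (4E)-N-methoxy-N,4-dimethyl-5-(2-methyl-1,3-dithian-2-yl)pent-4-enamide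
Product: 9 (4E)-N-methoxy-N,4-dimethyl-6-oxohept-4-enamide
Conditions: PhI(O2CCF3)2, MeCN–H2O (9:1), 0 °C
Reagents that add atoms: water, O
Why: oxidative dithioacetal hydrolysis with the hypervalent iodine reagent frees the methyl ketone quickly at low temperature, conditions under which the (E)-enone should not isomerise.

Step 5
Reactants: 9 (4E)-N-methoxy-N,4-dimethyl-6-oxohept-4-enamide
Product: 10 (4E)-N-methoxy-N,4-dimethyl-6-[(triisopropylsilyl)oxy]hepta-4,6-dienamide
Conditions: TIPSOTf, Et3N, CH2Cl2, 0 °C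
Reagents that add atoms: triisopropylsilyl trifluoromethanesulfonate, CC(C)[Si](OS(=O)(=O)C(F)(F)F)(C(C)C)C(C)C
Why: soft enolisation (O-silylation, then loss of a methyl proton to the amine) gives the cross-conjugated 2-silyloxy-1,3-diene without touching the amide or the alkene geometry, and the triisopropylsilyl group makes the enol ether robust enough for the next steps.

Step 6
Reactants: 10 (4E)-N-methoxy-N,4-dimethyl-6-[(triisopropylsilyl)oxy]hepta-4,6-dienamide; 11 allylmagnesium bromide
Product: 12 (7E)-7-methyl-9-[(triisopropylsilyl)oxy]deca-1,7,9-trien-4-one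
Conditions: 11, THF, −78 °C; then pH 7 buffer, cold
Reagents that add atoms: none
Why: Weinreb ketone synthesis, in which the chelated tetrahedral adduct survives until the quench so that the allyl group adds only once, and the cold neutral work-up keeps the β,γ-unsaturated ketone from conjugating.

Step 7
Reactants: 12 (7E)-7-methyl-9-[(triisopropylsilyl)oxy]deca-1,7,9-trien-4-one
Product: 13 (7E)-3-diazo-7-methyl-9-[(triisopropylsilyl)oxy]deca-1,7,9-trien-4-one
Conditions: p-ABSA, DBU, MeCN, 0 °C; used at once, kept cold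
Reagents that add atoms: 4-acetamidobenzenesulfonyl azide, CC(=O)Nc1ccc(cc1)S(=O)(=O)N=[N+]=[N-]
Why: Regitz diazo transfer to the doubly activated C3 methylene (allylic and α to the ketone), the most acidic site of the molecule, gives the vinyl diazoketone directly.

Step 8
Reactants: 13 (7E)-3-diazo-7-methyl-9-[(triisopropylsilyl)oxy]deca-1,7,9-trien-4-one
Product: 15 (1R)-1-methyl-9-[(triisopropylsilyl)oxy]bicyclo[5.3.0]deca-5,9-dien-4-one, via cis-divinylcyclopropane 14 (not isolated)
Conditions: Rh2(S-PTAD)4 (dirhodium tetrakis[(S)-(1-adamantyl)(N-phthalimido)acetate], 1 mol %), 2,2-dimethylbutane, −40 → 23 °C, slow addition of 13; then 40 °C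
Reagents that add atoms: none
Why: Loss of N2 gives a rhodium vinylcarbenoid at C5 that adds across the tethered C1=C10 alkene, and the cis-divinylcyclopropane 14 then undergoes a Cope [3,3] shift through a boat transition state, forming C7–C8 and breaking C5–C10; the closest known reaction type is the rhodium-catalysed tandem cyclopropanation/Cope rearrangement (formal [4+3] cycloaddition) of vinyl diazo carbonyl compounds with dienes in its intramolecular form. Ring A closes in the cyclopropanation as a five-membered ring in the exo sense (C5–C1 bond of a bicyclo[3.1.0]hexan-2-one), and ring B closes in the sigmatropic step as a seven-membered ring. The only new stereocentre, quaternary C1, is set by the chiral carboxylate ligands, which select the alkene face attacked by the carbenoid, and the Cope step does not touch it. The step needs the two vinyl groups cis on the cyclopropane, which the (E)-alkene from step 2 secures because alkene geometry is retained in the cycloaddition. It also needs attack at C1=C10 and not at the terminal enol ether C8=C9, which the three-atom tether secures, while slow addition at low temperature keeps the diazo compound from cyclising to a pyrazole.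

Step 9
Reactants: 15 (1R)-1-methyl-9-[(triisopropylsilyl)oxy]bicyclo[5.3.0]deca-5,9-dien-4-one
Product: 16 (1R)-9,9-(ethylenedioxy)-1-methylbicyclo[5.3.0]dec-5-en-4-one
Conditions: HOCH2CH2OH, CSA (cat.), CH2Cl2, 0 → 23 °C
Reagents that add atoms: ethylene glycol, OCCO
Why: acid-catalysed ketalisation of the enol ether (protonation at C10, addition of the diol, loss of the silanol) turns C9 into a dioxolane that is inert to borane, while the conjugated C4 ketone is not ketalised under these mild conditions.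

Step 10
Reactants: 16 (1R)-9,9-(ethylenedioxy)-1-methylbicyclo[5.3.0]dec-5-en-4-one
Product: 17 (1R,4S)-9,9-(ethylenedioxy)-1-methylbicyclo[5.3.0]dec-5-en-4-ol
Conditions: (R)-2-methyl-CBS-oxazaborolidine (0.2 equiv), catecholborane, toluene, −78 °C
Reagents that add atoms: none
Why: Corey–Bakshi–Shibata 1,2-reduction under reagent control, with the alkylidene carbon C5 as the large group, gives the (4S)-alcohol (OH cis to the C1 methyl), and catecholborane does not hydroborate the alkene.

Step 11
Reactants: 17 (1R,4S)-9,9-(ethylenedioxy)-1-methylbicyclo[5.3.0]dec-5-en-4-ol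
Product: 19 (1R,4S,5R,6S)-9,9-(ethylenedioxy)-1-methyl-6-(4,4,5,5-tetramethyl-1,3,2-dioxaborolan-2-yl)bicyclo[5.3.0]decan-4-ol, via C6 alkylborane 18 (not isolated)
Conditions: BH3·THF (3 equiv), THF, 0 → 23 °C; then pinacol, 23 °C; then H2O
Reagents that add atoms: borane–tetrahydrofuran, B.C1CCOC1; pinacol, CC(C)(O)C(C)(C)O
Why: hydroboration adds H and B syn across C5=C6 with boron on the less substituted C6, on the face away from both the C1 methyl and the C4 alkoxyborane, which sets C5–H trans to the methyl (trans ring fusion) and C6–B cis to C5–H in one event, and pinacol then turns the alkylborane into a boronate that masks the C6 hydroxyl.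

Step 12
Reactants: 19 (1R,4S,5R,6S)-9,9-(ethylenedioxy)-1-methyl-6-(4,4,5,5-tetramethyl-1,3,2-dioxaborolan-2-yl)bicyclo[5.3.0]decan-4-ol
Product: 20 (1R,5R,6S)-9,9-(ethylenedioxy)-1-methyl-6-(4,4,5,5-tetramethyl-1,3,2-dioxaborolan-2-yl)bicyclo[5.3.0]decan-4-one
Conditions: Dess–Martin periodinane, CH2Cl2, 23 °C
Reagents that add atoms: none
Why: Dess–Martin oxidation of the secondary alcohol runs without base, so the C–B bond and the epimerisable C5 centre next to the new ketone stay as they are.

Step 13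
Reactants: 20 (1R,5R,6S)-9,9-(ethylenedioxy)-1-methyl-6-(4,4,5,5-tetramethyl-1,3,2-dioxaborolan-2-yl)bicyclo[5.3.0]decan-4-one; 21 isopropylmagnesium chloride
Product: 23 (1R,4R,5S,6S)-9,9-(ethylenedioxy)-4-isopropyl-1-methylbicyclo[5.3.0]decane-4,6-diol, via boronate carbinol 22 (not isolated)
Conditions: 21, CeCl3 (anhydrous), THF, −78 → 0 °C; then H2O; then NaBO3·4H2O, THF–H2O, 23 °C
Reagents that add atoms: sodium perborate tetrahydrate, [Na+].[O-]OB=O.O.O.O.O
Why: organocerium 1,2-addition (low basicity suppresses enolisation and β-hydride reduction) from the α face, anti to the axial C1 methyl of the trans-fused ketone, sets the 4β-hydroxy-4α-isopropyl centre, and perborate then oxidises the C6–B bond (also in any borate complex formed) to C6–OH with retention.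

Step 14
Reactants: 24 4-hydroxybenzoic acid
Product: 26 4-[(tert-butyldimethylsilyl)oxy]benzoic acid, via silyl ester 25 (not isolated)
Conditions: TBSCl, imidazole, DMF, 23 °C; then AcOH–THF–H2O, 23 °C
Reagents that add atoms: tert-butyldimethylsilyl chloride, CC(C)(C)[Si](C)(C)Cl
Why: both acidic hydroxyl groups are silylated and the labile silyl ester alone is hydrolysed by weak aqueous acid, leaving the phenol protected.

Step 15
Reactants: 23 (1R,4R,5S,6S)-9,9-(ethylenedioxy)-4-isopropyl-1-methylbicyclo[5.3.0]decane-4,6-diol; 26 4-[(tert-butyldimethylsilyl)oxy]benzoic acid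
Product: 27 (1R,4R,5S,6S)-9,9-(ethylenedioxy)-4-hydroxy-4-isopropyl-1-methylbicyclo[5.3.0]decan-6-yl 4-[(tert-butyldimethylsilyl)oxy]benzoate
Conditions: DCC, DMAP (cat.), CH2Cl2, 23 °C
Reagents that add atoms: none
Why: Steglich esterification acylates only the secondary C6 hydroxyl, because the tertiary C4 hydroxyl is too hindered and C9 is still a ketal, and C6 keeps its configuration since its C–O bond is not broken.

Step 16
Reactants: 27 (1R,4R,5S,6S)-9,9-(ethylenedioxy)-4-hydroxy-4-isopropyl-1-methylbicyclo[5.3.0]decan-6-yl 4-[(tert-butyldimethylsilyl)oxy]benzoate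
Product: 28 (1R,4R,5S,6S)-4-hydroxy-4-isopropyl-1-methyl-9-oxobicyclo[5.3.0]decan-6-yl 4-[(tert-butyldimethylsilyl)oxy]benzoate
Conditions: PPTS (cat.), acetone–H2O, 45 °C
Reagents that add atoms: water, O
Why: mild acid hydrolysis of the dioxolane frees the C9 ketone, and the aryl silyl ether, the ester and the tertiary alcohol tolerate the weak acid.

Step 17
Reactants: 28 (1R,4R,5S,6S)-4-hydroxy-4-isopropyl-1-methyl-9-oxobicyclo[5.3.0]decan-6-yl 4-[(tert-butyldimethylsilyl)oxy]benzoate
Product: 30 (1R,4R,5S,6S)-8-[(dimethylamino)methyl]-4-isopropyl-1-methyl-9-oxo-4-[(trimethylsilyl)oxy]bicyclo[5.3.0]decan-6-yl 4-[(tert-butyldimethylsilyl)oxy]benzoate, via bis(trimethylsilyl) enol ether 29 (not isolated)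
Conditions: TMSOTf (3 equiv), Et3N, CH2Cl2, 0 °C; then Me2N=CH2 I (Eschenmoser's salt), CH2Cl2, 23 °C; then H2O
Reagents that add atoms: trimethylsilyl trifluoromethanesulfonate, C[Si](C)(C)OS(=O)(=O)C(F)(F)F; N,N-dimethylmethyleneiminium iodide, C=[N+](C)C.[I-]
Why: soft enolisation forms the silyl enol ether toward the less hindered C8 (C10 is neopentyl) and caps the tertiary alcohol, and the Mannich reaction with Eschenmoser's salt then puts the C14 carbon on C8 without a strongly basic enolate that could attack the ester; the new C8 centre is formed as a mixture and disappears in step 18.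

Step 18
Reactants: 30 (1R,4R,5S,6S)-8-[(dimethylamino)methyl]-4-isopropyl-1-methyl-9-oxo-4-[(trimethylsilyl)oxy]bicyclo[5.3.0]decan-6-yl 4-[(tert-butyldimethylsilyl)oxy]benzoate
Product: 32 (1R,4R,5S,6S)-4-isopropyl-1-methyl-8-methylidene-9-oxo-4-[(trimethylsilyl)oxy]bicyclo[5.3.0]decan-6-yl 4-[(tert-butyldimethylsilyl)oxy]benzoate, via trimethylammonium iodide 31 (not isolated)
Conditions: MeI, CH2Cl2, 23 °C; then aq. NaHCO3, CH2Cl2, 23 °C
Reagents that add atoms: none
Why: N-methylation followed by E1cB (Hofmann-type) loss of trimethylamine gives the 8-methylidene ketone under weakly basic conditions that spare the ester and the aryl silyl ether.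

Step 19
Reactants: 32 (1R,4R,5S,6S)-4-isopropyl-1-methyl-8-methylidene-9-oxo-4-[(trimethylsilyl)oxy]bicyclo[5.3.0]decan-6-yl 4-[(tert-butyldimethylsilyl)oxy]benzoate
Product: 33 (1R,4R,5S,6S,9R)-9-hydroxy-4-isopropyl-1-methyl-8-methylidene-4-[(trimethylsilyl)oxy]bicyclo[5.3.0]decan-6-yl 4-[(tert-butyldimethylsilyl)oxy]benzoate
Conditions: NaBH4, CeCl3·7H2O, MeOH, −78 °C
Reagents that add atoms: none
Why: Luche 1,2-reduction of the enone, with hydride approaching C9 from the α face away from the axial C1 methyl, should give the 9β (9R) allylic alcohol and leaves the ester alone; any loss of the labile tertiary trimethylsilyl ether here is harmless because step 20 removes it anyway.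

Step 20
Reactants: 33 (1R,4R,5S,6S,9R)-9-hydroxy-4-isopropyl-1-methyl-8-methylidene-4-[(trimethylsilyl)oxy]bicyclo[5.3.0]decan-6-yl 4-[(tert-butyldimethylsilyl)oxy]benzoate
Product: 34 (1R,4R,5S,6S,9R)-4,9-dihydroxy-4-isopropyl-1-methyl-8-methylidenebicyclo[5.3.0]decan-6-yl 4-hydroxybenzoate
Conditions: KHF2, MeOH, 23 °C
Reagents that add atoms: none
Why: fluoride-driven desilylation in methanol cleaves the aryl silyl ether and the tertiary trimethylsilyl ether under near-neutral conditions, so the ester does not migrate or cleave and no stereocentre is touched.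

Compound list
1 | 2-methyl-1,3-dithiane | CC1SCCCS1 | starting material
2 | methacrolein (2-methylprop-2-enal) | CC(=C)C=O | starting material
3 | 2-lithio-2-methyl-1,3-dithiane | [Li]C1(C)SCCCS1 | intermediate
4 | 2-methyl-1-(2-methyl-1,3-dithian-2-yl)prop-2-en-1-ol (racemic) | CC(=C)C(O)C1(C)SCCCS1 | intermediate
5 | triethyl orthoacetate | CCOC(C)(OCC)OCC | starting material
6 | mixed ketene acetal, 2-[1-(1-ethoxyethenyloxy)-2-methylprop-2-enyl]-2-methyl-1,3-dithiane | C=C(OCC)OC(C(C)=C)C1(C)SCCCS1 | intermediate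
7 | ethyl (4E)-4-methyl-5-(2-methyl-1,3-dithian-2-yl)pent-4-enoate | CCOC(=O)CC/C(C)=C/C1(C)SCCCS1 | intermediate
8 | (4E)-N-methoxy-N,4-dimethyl-5-(2-methyl-1,3-dithian-2-yl)pent-4-enamide | CON(C)C(=O)CC/C(C)=C/C1(C)SCCCS1 | intermediate
9 | (4E)-N-methoxy-N,4-dimethyl-6-oxohept-4-enamide | CON(C)C(=O)CC/C(C)=C/C(C)=O | intermediate
10 | (4E)-N-methoxy-N,4-dimethyl-6-[(triisopropylsilyl)oxy]hepta-4,6-dienamide | CON(C)C(=O)CC/C(C)=C/C(=C)O[Si](C(C)C)(C(C)C)C(C)C | intermediate
11 | allylmagnesium bromide | C=CC[Mg]Br | starting material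
12 | (7E)-7-methyl-9-[(triisopropylsilyl)oxy]deca-1,7,9-trien-4-one | C=CCC(=O)CC/C(C)=C/C(=C)O[Si](C(C)C)(C(C)C)C(C)C | intermediate
13 | (7E)-3-diazo-7-methyl-9-[(triisopropylsilyl)oxy]deca-1,7,9-trien-4-one (key-step precursor) | C=CC(=[N+]=[N-])C(=O)CC/C(C)=C/C(=C)O[Si](C(C)C)(C(C)C)C(C)C | intermediate
14 | (1S,5R,6R)-1-ethenyl-5-methyl-6-{1-[(triisopropylsilyl)oxy]ethenyl}bicyclo[3.1.0]hexan-2-one (von Baeyer locants; ethenyl, methyl and silyloxyethenyl groups all cis on the cyclopropane) | C=C[C@@]12C(=O)CC[C@]1(C)[C@H]2C(=C)O[Si](C(C)C)(C(C)C)C(C)C | intermediate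
15 | (1R)-1-methyl-9-[(triisopropylsilyl)oxy]bicyclo[5.3.0]deca-5,9-dien-4-one, i.e. (3aR)-3a-methyl-5-[(triisopropylsilyl)oxy]-3,3a,6,7-tetrahydroazulen-1(2H)-one (C4 ketone, C5=C6, C9=C10 silyl enol ether) | C[C@]12CCC(=O)C1=CCCC(O[Si](C(C)C)(C(C)C)C(C)C)=C2 | intermediate
16 | (1R)-9,9-(ethylenedioxy)-1-methylbicyclo[5.3.0]dec-5-en-4-one | C[C@]12CCC(=O)C1=CCCC3(OCCO3)C2 | intermediate
17 | (1R,4S)-9,9-(ethylenedioxy)-1-methylbicyclo[5.3.0]dec-5-en-4-ol (OH cis to the C1 methyl) | C[C@]12CC[C@H](O)C1=CCCC3(OCCO3)C2 | intermediate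
18 | (1R,4S,5R,6S)-6-boranyl-4-(boranyloxy)-9,9-(ethylenedioxy)-1-methylbicyclo[5.3.0]decane | C1C[C@H](B)[C@@H]2[C@](C)(CC[C@@H]2OB)CC13OCCO3 | intermediate
19 | (1R,4S,5R,6S)-9,9-(ethylenedioxy)-1-methyl-6-(4,4,5,5-tetramethyl-1,3,2-dioxaborolan-2-yl)bicyclo[5.3.0]decan-4-ol (H5 trans to the C1 methyl; boron cis to H5) | C1C[C@H](B2OC(C)(C)C(C)(C)O2)[C@@H]2[C@](C)(CC[C@@H]2O)CC13OCCO3 | intermediate
20 | (1R,5R,6S)-9,9-(ethylenedioxy)-1-methyl-6-(4,4,5,5-tetramethyl-1,3,2-dioxaborolan-2-yl)bicyclo[5.3.0]decan-4-one | C1C[C@H](B2OC(C)(C)C(C)(C)O2)[C@@H]2[C@](C)(CCC2=O)CC13OCCO3 | intermediate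
21 | isopropylmagnesium chloride | CC(C)[Mg]Cl | starting material
22 | (1R,4R,5R,6S)-9,9-(ethylenedioxy)-4-isopropyl-1-methyl-6-(4,4,5,5-tetramethyl-1,3,2-dioxaborolan-2-yl)bicyclo[5.3.0]decan-4-ol | C1C[C@H](B2OC(C)(C)C(C)(C)O2)[C@@H]2[C@](C)(CC[C@@]2(O)C(C)C)CC13OCCO3 | intermediate
23 | (1R,4R,5S,6S)-9,9-(ethylenedioxy)-4-isopropyl-1-methylbicyclo[5.3.0]decane-4,6-diol | C1C[C@H](O)[C@@H]2[C@](C)(CC[C@@]2(O)C(C)C)CC13OCCO3 | intermediate
24 | 4-hydroxybenzoic acid | O=C(O)c1ccc(O)cc1 | starting material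
25 | tert-butyldimethylsilyl 4-[(tert-butyldimethylsilyl)oxy]benzoate | CC(C)(C)[Si](C)(C)OC(=O)c1ccc(O[Si](C)(C)C(C)(C)C)cc1 | intermediate
26 | 4-[(tert-butyldimethylsilyl)oxy]benzoic acid | CC(C)(C)[Si](C)(C)Oc1ccc(cc1)C(=O)O | intermediate
27 | (1R,4R,5S,6S)-9,9-(ethylenedioxy)-4-hydroxy-4-isopropyl-1-methylbicyclo[5.3.0]decan-6-yl 4-[(tert-butyldimethylsilyl)oxy]benzoate | C1C[C@H](OC(=O)c2ccc(O[Si](C)(C)C(C)(C)C)cc2)[C@@H]2[C@](C)(CC[C@@]2(O)C(C)C)CC13OCCO3 | intermediate
28 | (1R,4R,5S,6S)-4-hydroxy-4-isopropyl-1-methyl-9-oxobicyclo[5.3.0]decan-6-yl 4-[(tert-butyldimethylsilyl)oxy]benzoate | O=C1CC[C@H](OC(=O)c2ccc(O[Si](C)(C)C(C)(C)C)cc2)[C@@H]2[C@](C)(CC[C@@]2(O)C(C)C)C1 | intermediate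
29 | (1R,4R,5S,6S)-4-isopropyl-1-methyl-4,9-bis[(trimethylsilyl)oxy]bicyclo[5.3.0]dec-8-en-6-yl 4-[(tert-butyldimethylsilyl)oxy]benzoate | C[Si](C)(C)OC1=CC[C@H](OC(=O)c2ccc(O[Si](C)(C)C(C)(C)C)cc2)[C@@H]2[C@](C)(CC[C@@]2(O[Si](C)(C)C)C(C)C)C1 | intermediate
30 | (1R,4R,5S,6S)-8-[(dimethylamino)methyl]-4-isopropyl-1-methyl-9-oxo-4-[(trimethylsilyl)oxy]bicyclo[5.3.0]decan-6-yl 4-[(tert-butyldimethylsilyl)oxy]benzoate (mixture of C8 epimers) | CN(C)CC1C[C@H](OC(=O)c2ccc(O[Si](C)(C)C(C)(C)C)cc2)[C@@H]2[C@](C)(CC[C@@]2(O[Si](C)(C)C)C(C)C)CC1=O | intermediate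
31 | trimethylammonium iodide of 30 (C8 epimers) | C[N+](C)(C)CC1C[C@H](OC(=O)c2ccc(O[Si](C)(C)C(C)(C)C)cc2)[C@@H]2[C@](C)(CC[C@@]2(O[Si](C)(C)C)C(C)C)CC1=O.[I-] | intermediate
32 | (1R,4R,5S,6S)-4-isopropyl-1-methyl-8-methylidene-9-oxo-4-[(trimethylsilyl)oxy]bicyclo[5.3.0]decan-6-yl 4-[(tert-butyldimethylsilyl)oxy]benzoate | C=C1C[C@H](OC(=O)c2ccc(O[Si](C)(C)C(C)(C)C)cc2)[C@@H]2[C@](C)(CC[C@@]2(O[Si](C)(C)C)C(C)C)CC1=O | intermediate
33 | (1R,4R,5S,6S,9R)-9-hydroxy-4-isopropyl-1-methyl-8-methylidene-4-[(trimethylsilyl)oxy]bicyclo[5.3.0]decan-6-yl 4-[(tert-butyldimethylsilyl)oxy]benzoate | C=C1C[C@H](OC(=O)c2ccc(O[Si](C)(C)C(C)(C)C)cc2)[C@@H]2[C@](C)(CC[C@@]2(O[Si](C)(C)C)C(C)C)C[C@H]1O | intermediate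
34 | (1R,4R,5S,6S,9R)-4,9-dihydroxy-4-isopropyl-1-methyl-8-methylidenebicyclo[5.3.0]decan-6-yl 4-hydroxybenzoate (CNP0164257.2) | C=C1C[C@H](OC(=O)c2ccc(O)cc2)[C@@H]2[C@](C)(CC[C@@]2(O)C(C)C)C[C@H]1O | target

Total step count: 20. Longest linear sequence: 19 steps (steps 1–13 and 15–20; step 14 is a one-step side branch).

Steps most likely to fail

Step 8. What may go wrong: the chiral carboxylate ligands may select the faces of C1=C10 poorly for a ketone-tethered carbenoid, or the diazo compound may cyclise to a pyrazole before the carbenoid forms. Fallback: starting from 13, the same tandem reaction is run with achiral dirhodium tetraacetate, Rh2(OAc)4, to give, by way of the racemic cis-divinylcyclopropane F1, the racemic dienone F2. This is ketalised as in step 9 to the racemic ketal F3 and reduced with the (R)-CBS catalyst as in step 10. Because that reduction is reagent-controlled, the two enantiomers become diastereomers, 17 and its (1S,4S) isomer F4, which are separated by chromatography. The route is rejoined at 17.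

Step 11. What may go wrong: borane may add to the wrong face of C5=C6 and give the cis ring fusion, or the alkylborane may not convert cleanly into the pinacol boronate. Fallback: starting from ketal enone 16 and bypassing steps 10–12, copper-catalysed conjugate borylation (CuCl, NaOt-Bu, Xantphos, B2pin2, MeOH, THF, 23 °C) gives the β-boryl ketone 20 directly. The ring-fusion hydrogen then comes from protonation of the enolate, so the C5 configuration would have to be checked at that point. No compound outside the list is made (F0), and the route is rejoined at 20.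

Step 7. What may go wrong: diazo transfer may go to the wrong α position, or the unsubstituted vinyl diazoketone may be lost by 1,5-electrocyclisation under the basic transfer conditions. Fallback: starting from Weinreb amide 10, methylmagnesium bromide gives the methyl ketone F5. Kinetic enolisation with LiN(SiMe3)2 and acylation with CF3CO2CH2CF3 give the trifluoroacetyl diketone F6, which is not isolated and undergoes detrifluoroacetylative diazo transfer (MsN3, Et3N) to the diazomethyl ketone F7. Aldol addition of F7 to acetaldehyde (LiN(i-Pr)2, THF, −78 °C) gives the β-hydroxy diazoketone F8, and dehydration (MsCl, Et3N, 0 °C) forms the vinyl group last. The route is rejoined at 13.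

Further compounds
F1 | step 8 | racemic cis-divinylcyclopropane, rel-(1S,5R,6R)-1-ethenyl-5-methyl-6-{1-[(triisopropylsilyl)oxy]ethenyl}bicyclo[3.1.0]hexan-2-one (racemate; one enantiomer drawn) | C=C[C@@]12C(=O)CC[C@]1(C)[C@H]2C(=C)O[Si](C(C)C)(C(C)C)C(C)C
F2 | step 8 | racemic 1-methyl-9-[(triisopropylsilyl)oxy]bicyclo[5.3.0]deca-5,9-dien-4-one | CC12CCC(=O)C1=CCCC(O[Si](C(C)C)(C(C)C)C(C)C)=C2
F3 | step 8 | racemic 9,9-(ethylenedioxy)-1-methylbicyclo[5.3.0]dec-5-en-4-one | CC12CCC(=O)C1=CCCC3(OCCO3)C2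
F4 | step 8 | (1S,4S)-9,9-(ethylenedioxy)-1-methylbicyclo[5.3.0]dec-5-en-4-ol (OH trans to the C1 methyl) | C[C@@]12CC[C@H](O)C1=CCCC3(OCCO3)C2
F5 | step 7 | (5E)-5-methyl-7-[(triisopropylsilyl)oxy]octa-5,7-dien-2-one | CC(=O)CC/C(C)=C/C(=C)O[Si](C(C)C)(C(C)C)C(C)C
F6 | step 7 | (7E)-1,1,1-trifluoro-7-methyl-9-[(triisopropylsilyl)oxy]deca-7,9-diene-2,4-dione | O=C(CC(=O)CC/C(C)=C/C(=C)O[Si](C(C)C)(C(C)C)C(C)C)C(F)(F)F
F7 | step 7 | (5E)-1-diazo-5-methyl-7-[(triisopropylsilyl)oxy]octa-5,7-dien-2-one | [N-]=[N+]=CC(=O)CC/C(C)=C/C(=C)O[Si](C(C)C)(C(C)C)C(C)C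
F8 | step 7 | (7E)-3-diazo-2-hydroxy-7-methyl-9-[(triisopropylsilyl)oxy]deca-7,9-dien-4-one (racemic) | CC(O)C(=[N+]=[N-])C(=O)CC/C(C)=C/C(=C)O[Si](C(C)C)(C(C)C)C(C)C
F0 | step 11 | none | none
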